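**Retrosynthetic overview** (flavonoid numbering O1, C2, C3, C4, C4a, C5–C8, C8a is used for every compound)
1. Rings B and D are bought. Ketone 1 supplies C4a, C8a, C8 and the 8-benzyl arm. Glycidate 2 supplies C2, C3, C4, ring B and both stereocentres. A Claisen C4–C4a bond joins them as epoxy-β-diketone 3.
2. Malonyl dichloride 4 is the C5–C6–C7 unit of ring A.
3. Key disconnection, one flask and two rings: O1–C2 first (ring C, epoxide opening, 3 → 5). Then C8–C7 and C4a–C5 (ring A, formal [3+3], 5 → 6 → 7 → 8 → 9).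
4. O1–C8a exists before ring A does, so the benzyl group can only end at C8. No 6- versus 8-isomer problem arises.
5. Last disconnection: the two methyl ethers and the silyl ether of 9 are removed together to give target 10.

Assumption: methyl (2R,3S)-3-(4-methoxyphenyl)glycidate 2, the bulk intermediate of diltiazem manufacture, counts as a cheap commercial starting material.
Abbreviations: TBS = tert-butyldimethylsilyl, Tf = trifluoromethanesulfonyl.

**Step 1**
Reactants: 1 anisylacetone [4-(4-methoxyphenyl)butan-2-one]; 2 methyl (2R,3S)-3-(4-methoxyphenyl)oxirane-2-carboxylate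
Product: 3 1-[(2R,3S)-3-(4-methoxyphenyl)oxiran-2-yl]-5-(4-methoxyphenyl)pentane-1,3-dione (largely enolised)
Conditions: LiN(iPr)2 (2.1 equiv), 1 (2.2 equiv), THF, −78 °C, 45 min; then 2 (1.0 equiv), −78 → −30 °C, 2 h; AcOH (2.2 equiv), −78 °C; cold pH 7 work-up, used crude the same day
Reagents that add atoms: none
Why: Crossed Claisen condensation in which the kinetic methyl-side lithium enolate of 1 adds to the inductively activated ester carbonyl of 2 faster than to the oxirane at low temperature, deprotonation of the β-diketone drives it forward, and both oxirane stereocentres are untouched because an oxirane C–H does not enolise.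

**Step 2 (key step)**
Reactants: 3 epoxy-β-diketone; 4 malonyl dichloride
Product: 9 (2R,3R)-3-(tert-butyldimethylsilyloxy)-5,7-dihydroxy-8-(4-methoxybenzyl)-2-(4-methoxyphenyl)chroman-4-one, via silyloxy dihydropyranone 5 (not isolated), via bis-silyl dienol ether 6 (not isolated), via keto acid chloride 7 (not isolated), via dienylketene 8 (not isolated)
Conditions: one flask, CH2Cl2 (0.02 M): TBSOTf (1.1 equiv), Et3N (1.2 equiv), −78 °C, 30 min; then TBSOTf (1.1 equiv), Et3N (1.2 equiv), −78 → 0 °C, 1 h; then 4 (1.1 equiv), −78 → 23 °C, 12 h; aq NaHCO3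
Reagents that add atoms: tert-butyldimethylsilyl trifluoromethanesulfonate (TBSOTf), CC(C)(C)[Si](C)(C)OS(=O)(=O)C(F)(F)F
Why: Proposed new method: silyl triflate activation of the p-anisyl epoxide lets the C8a enol oxygen close ring C by 6-endo attack at the benzylic carbon with inversion (the mode by which 2'-hydroxychalcone epoxides give trans-dihydroflavonols, and any cationic leakage also collapses to the diequatorial trans isomer), so C2 becomes R while C3 keeps the R configuration of 2 and is capped as its silyl ether; soft enolisation at the unhindered C8 methylene rather than at the crowded silyloxy-bearing C3–H gives 6, a Chan-type 1,3-bis-nucleophile whose terminal carbon C8 is acylated by 4; 7 loses HCl to dienylketene 8, for which C4a–C5 closure by 6π electrocyclisation is the only six-membered option, and tautomerisation gives ring A; the closest known reactions are the Effenberger synthesis of phloroglucinol ethers from enol ethers and malonyl dichloride, the [3+3] cyclisation of 1,3-bis(silyl enol ethers) and the last stage of the Danheiser benzannulation.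

**Step 3**
Reactants: 9 protected chromanone
Product: 10 (2R,3R)-3,5,7-trihydroxy-8-(4-hydroxybenzyl)-2-(4-hydroxyphenyl)chroman-4-one
Conditions: BBr3 (8 equiv), CH2Cl2, −78 → 0 °C, 3 h; then H2O, 0 °C; THF added, 23 °C, 1 h
Reagents that add atoms: none
Why: Lewis-acid ether cleavage in which bromide attacks the methyl groups of the boron-coordinated aryl ethers and the silyl ether falls to BBr3 and the aqueous HBr of the quench, while the boron chelate formed at once between O5 and the C4 carbonyl holds ring C in place, so C3 is untouched and any reversible C2–O1 ionisation can only re-close through O1 to the more stable trans isomer.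

**Compound list**
1 | 4-(4-methoxyphenyl)butan-2-one | CC(=O)CCc1ccc(OC)cc1 | starting material
2 | methyl (2R,3S)-3-(4-methoxyphenyl)oxirane-2-carboxylate | COC(=O)[C@@H]1O[C@H]1c1ccc(OC)cc1 | starting material
3 | 1-[(2R,3S)-3-(4-methoxyphenyl)oxiran-2-yl]-5-(4-methoxyphenyl)pentane-1,3-dione (drawn as diketo tautomer) | COc1ccc(CCC(=O)CC(=O)[C@@H]2O[C@H]2c2ccc(OC)cc2)cc1 | intermediate
4 | malonyl dichloride | O=C(Cl)CC(=O)Cl | starting material
5 | (2R,3R)-3-(tert-butyldimethylsilyloxy)-2-(4-methoxyphenyl)-6-[2-(4-methoxyphenyl)ethyl]-2,3-dihydro-4H-pyran-4-one | O=C1C=C(CCc2ccc(OC)cc2)O[C@H](c2ccc(OC)cc2)[C@H]1O[Si](C)(C)C(C)(C)C | intermediate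
6 | (2R,3R)-3,4-bis(tert-butyldimethylsilyloxy)-2-(4-methoxyphenyl)-6-[2-(4-methoxyphenyl)ethylidene]-3,6-dihydro-2H-pyran (alkene geometry not controlled and of no consequence) | CC(C)(C)[Si](C)(C)OC1=CC(=CCc2ccc(OC)cc2)O[C@H](c2ccc(OC)cc2)[C@H]1O[Si](C)(C)C(C)(C)C | intermediate
7 | 4-[(2R,3R)-3-(tert-butyldimethylsilyloxy)-2-(4-methoxyphenyl)-4-oxo-3,4-dihydro-2H-pyran-6-yl]-5-(4-methoxyphenyl)-3-oxopentanoyl chloride (C4 of the chain epimeric, enolisable) | O=C1C=C(C(Cc2ccc(OC)cc2)C(=O)CC(=O)Cl)O[C@H](c2ccc(OC)cc2)[C@H]1O[Si](C)(C)C(C)(C)C | intermediate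
8 | (2R,3R)-3-(tert-butyldimethylsilyloxy)-6-[3-hydroxy-1-(4-methoxyphenyl)-5-oxopenta-2,4-dien-2-yl]-2-(4-methoxyphenyl)-2,3-dihydro-4H-pyran-4-one (dienylketene) | O=C1C=C(C(Cc2ccc(OC)cc2)=C(O)C=C=O)O[C@H](c2ccc(OC)cc2)[C@H]1O[Si](C)(C)C(C)(C)C | intermediate
9 | (2R,3R)-3-(tert-butyldimethylsilyloxy)-5,7-dihydroxy-8-(4-methoxybenzyl)-2-(4-methoxyphenyl)chroman-4-one | O=C1c2c(O)cc(O)c(Cc3ccc(OC)cc3)c2O[C@H](c2ccc(OC)cc2)[C@H]1O[Si](C)(C)C(C)(C)C | intermediate
10 | (2R,3R)-3,5,7-trihydroxy-8-(4-hydroxybenzyl)-2-(4-hydroxyphenyl)chroman-4-one | O=C1c2c(O)cc(O)c(Cc3ccc(O)cc3)c2O[C@H](c2ccc(O)cc2)[C@H]1O | target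

**Total step count:** 3. **Longest linear sequence:** 3.

**Steps most likely to fail, highest risk first**

**Step 2.** Four things can go wrong:
- a 1,2-acyl shift of the activated epoxide;
- enolisation at C3 instead of C8;
- first acylation at C4a followed by closure through O4 to a pyranopyrone;
- oligomerisation.

The fallback sets out from 3 and comes back at 10. It ties the C5–C7 unit to C8 before any ring is closed, so ring A closes intramolecularly. 3 is deprotonated twice with LiN(iPr)2 in THF at −78 °C. The oxirane C–H cannot enolise, so the second charge sits on C8. The dianion is acylated there by tert-butyl 3-chloro-3-oxopropanoate to give tert-butyl 4-(4-methoxybenzyl)-7-[(2R,3S)-3-(4-methoxyphenyl)oxiran-2-yl]-3,5,7-trioxoheptanoate F3. Camphorsulfonic acid (5 mol %) in toluene at 0 °C closes ring C to tert-butyl 4-[(2R,3R)-3-hydroxy-2-(4-methoxyphenyl)-4-oxo-3,4-dihydro-2H-pyran-6-yl]-5-(4-methoxyphenyl)-3-oxopentanoate F4. Solid NaHCO3 is added and the same dilute solution is heated at 110 °C. tert-Butanol is lost to give the 3-hydroxy dienylketene F5, which has no oxygen nucleophile within reach of a six-membered closure. It electrocyclises onto C4a to give (2R,3R)-3,5,7-trihydroxy-8-(4-methoxybenzyl)-2-(4-methoxyphenyl)chroman-4-one F6. F6 is demethylated under the step 3 conditions to 10.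

**Step 3.** Three things can go wrong:
- Lewis-acid opening of C2–O1 with epimerisation;
- re-closure through O5, which would move the benzyl group to C6;
- loss of the benzyl group.

The fallback sets out from 4, which it keeps as the C5–C7 unit, and comes back at 10. It replaces methyl by silyl so that the last step is a fluoride desilylation.
- Raspberry ketone with TBSCl and imidazole gives 4-[4-(tert-butyldimethylsilyloxy)phenyl]butan-2-one F7.
- Methyl 4-hydroxycinnamate is silylated in the same way to methyl (E)-3-[4-(tert-butyldimethylsilyloxy)phenyl]prop-2-enoate F8.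
- F8 is epoxidised with KHSO5 and the L-sorbose-derived enantiomer of the fructose diacetate ketone to methyl (2R,3S)-3-[4-(tert-butyldimethylsilyloxy)phenyl]oxirane-2-carboxylate F9.
- Claisen condensation of F7 with F9 as in step 1 gives the bis-silyl epoxy-β-diketone F10.
- The one-flask sequence of step 2 with 4 runs through the tris-silyl dihydropyranone F11, the tetrakis-silyl dienol ether F12, the tris-silyl keto acid chloride F13 and the tris-silyl dienylketene F14 to the tris-silyl chromanone F15.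
- Et3N·3HF in MeCN at 0 → 23 °C strips all three silyl groups to give 10.

**Step 1.** The enolate may attack the oxirane, acylation may be sluggish, or 3 may cyclise during work-up. The fallback sets out from 2 and comes back at 3. It replaces the acylation by aldol addition and oxidation. iBu2AlH in toluene at −78 °C reduces 2 to (2R,3S)-3-(4-methoxyphenyl)oxirane-2-carbaldehyde F1. The lithium enolate of 1 adds to F1 at −78 °C to give 1-hydroxy-1-[(2S,3S)-3-(4-methoxyphenyl)oxiran-2-yl]-5-(4-methoxyphenyl)pentan-3-one F2. F2 has the same spatial arrangement at the oxirane as 2 and is a mixture of carbinol epimers. Dess–Martin periodinane buffered with NaHCO3 oxidises F2 to 3.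

**Further compounds**
F1 | step 1 | (2R,3S)-3-(4-methoxyphenyl)oxirane-2-carbaldehyde | O=C[C@@H]1O[C@H]1c1ccc(OC)cc1
F2 | step 1 | 1-hydroxy-1-[(2S,3S)-3-(4-methoxyphenyl)oxiran-2-yl]-5-(4-methoxyphenyl)pentan-3-one (carbinol epimers) | COc1ccc(CCC(=O)CC(O)[C@@H]2O[C@H]2c2ccc(OC)cc2)cc1
F3 | step 2 | tert-butyl 4-(4-methoxybenzyl)-7-[(2R,3S)-3-(4-methoxyphenyl)oxiran-2-yl]-3,5,7-trioxoheptanoate | CC(C)(C)OC(=O)CC(=O)C(Cc1ccc(OC)cc1)C(=O)CC(=O)[C@@H]1O[C@H]1c1ccc(OC)cc1
F4 | step 2 | tert-butyl 4-[(2R,3R)-3-hydroxy-2-(4-methoxyphenyl)-4-oxo-3,4-dihydro-2H-pyran-6-yl]-5-(4-methoxyphenyl)-3-oxopentanoate | O=C1C=C(C(Cc2ccc(OC)cc2)C(=O)CC(=O)OC(C)(C)C)O[C@H](c2ccc(OC)cc2)[C@H]1O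
F5 | step 2 | (2R,3R)-3-hydroxy-6-[3-hydroxy-1-(4-methoxyphenyl)-5-oxopenta-2,4-dien-2-yl]-2-(4-methoxyphenyl)-2,3-dihydro-4H-pyran-4-one (3-hydroxy dienylketene) | O=C1C=C(C(Cc2ccc(OC)cc2)=C(O)C=C=O)O[C@H](c2ccc(OC)cc2)[C@H]1O
F6 | step 2 | (2R,3R)-3,5,7-trihydroxy-8-(4-methoxybenzyl)-2-(4-methoxyphenyl)chroman-4-one | O=C1c2c(O)cc(O)c(Cc3ccc(OC)cc3)c2O[C@H](c2ccc(OC)cc2)[C@H]1O
F7 | step 3 | 4-[4-(tert-butyldimethylsilyloxy)phenyl]butan-2-one | CC(=O)CCc1ccc(O[Si](C)(C)C(C)(C)C)cc1
F8 | step 3 | methyl (E)-3-[4-(tert-butyldimethylsilyloxy)phenyl]prop-2-enoate | COC(=O)/C=C/c1ccc(O[Si](C)(C)C(C)(C)C)cc1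
F9 | step 3 | methyl (2R,3S)-3-[4-(tert-butyldimethylsilyloxy)phenyl]oxirane-2-carboxylate | COC(=O)[C@@H]1O[C@H]1c1ccc(O[Si](C)(C)C(C)(C)C)cc1
F10 | step 3 | 1-{(2R,3S)-3-[4-(tert-butyldimethylsilyloxy)phenyl]oxiran-2-yl}-5-[4-(tert-butyldimethylsilyloxy)phenyl]pentane-1,3-dione (bis-silyl epoxy-β-diketone) | CC(C)(C)[Si](C)(C)Oc1ccc(CCC(=O)CC(=O)[C@@H]2O[C@H]2c2ccc(O[Si](C)(C)C(C)(C)C)cc2)cc1
F11 | step 3 | tris-silyl dihydropyranone, the analogue of 5 with both OMe replaced by OTBS | O=C1C=C(CCc2ccc(O[Si](C)(C)C(C)(C)C)cc2)O[C@H](c2ccc(O[Si](C)(C)C(C)(C)C)cc2)[C@H]1O[Si](C)(C)C(C)(C)C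
F12 | step 3 | tetrakis-silyl dienol ether, the analogue of 6 with both OMe replaced by OTBS | CC(C)(C)[Si](C)(C)OC1=CC(=CCc2ccc(O[Si](C)(C)C(C)(C)C)cc2)O[C@H](c2ccc(O[Si](C)(C)C(C)(C)C)cc2)[C@H]1O[Si](C)(C)C(C)(C)C
F13 | step 3 | tris-silyl keto acid chloride, the analogue of 7 with both OMe replaced by OTBS | O=C1C=C(C(Cc2ccc(O[Si](C)(C)C(C)(C)C)cc2)C(=O)CC(=O)Cl)O[C@H](c2ccc(O[Si](C)(C)C(C)(C)C)cc2)[C@H]1O[Si](C)(C)C(C)(C)C
F14 | step 3 | tris-silyl dienylketene, the analogue of 8 with both OMe replaced by OTBS | O=C1C=C(C(Cc2ccc(O[Si](C)(C)C(C)(C)C)cc2)=C(O)C=C=O)O[C@H](c2ccc(O[Si](C)(C)C(C)(C)C)cc2)[C@H]1O[Si](C)(C)C(C)(C)C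
F15 | step 3 | (2R,3R)-3-(tert-butyldimethylsilyloxy)-8-[4-(tert-butyldimethylsilyloxy)benzyl]-2-[4-(tert-butyldimethylsilyloxy)phenyl]-5,7-dihydroxychroman-4-one (tris-silyl chromanone) | O=C1c2c(O)cc(O)c(Cc3ccc(O[Si](C)(C)C(C)(C)C)cc3)c2O[C@H](c2ccc(O[Si](C)(C)C(C)(C)C)cc2)[C@H]1O[Si](C)(C)C(C)(C)C
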